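Ring B of the target (C5–C10) carries oxygen at C6, the C7=C8 alkene with its methyl group and the methylated quaternary C10. This is the pattern of 2,6-dimethyl-1,4-benzoquinone, and the second quinone carbonyl sits at C9, where C11 must be attached. The plan therefore cuts C1–C10 and C4–C5 and releases ring A (C1–C4) as a 2-silyloxydiene with a dimethylated terminus. One catalytic enantioselective Diels–Alder reaction of the quinone with this diene closes ring A, creates C10 and delivers C3, C6 and C9 as three distinguishable oxygen functions. After early C5 epimerisation to the trans-decalin, C10 controls every later stereocentre.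

Key step: step 3

Numbering: drimane numbering is used throughout (C3 oxygen, C4 CMe2, C5 and C10 ring fusion, C6, C7=C8, C9, C11 = CH2OAr). Faces are named relative to the C10 methyl group.

Assumption: the sense of induction in step 3 is assigned from the usual binding model of this catalyst class (boron on the C6 oxygen lone pair beside C5–H, a C5–H···O contact to the ring oxygen, one C-phenyl group covering the rear face). If the first enantiomer assay shows the mirror image of 5, the equally available (R)-catalyst is used and nothing else changes.

Step 1
Reactants: 1 4-methylpent-1-en-3-ol (racemic)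
Product: 2 4-methylpent-1-en-3-one (isopropyl vinyl ketone)
Conditions: IBX (1.3 equiv), EtOAc, 75 °C, trace BHT; filter, distil
Reagents that add atoms: none
Why: IBX oxidation of a secondary allylic alcohol under neutral, non-nucleophilic conditions should give the polymerisation-prone vinyl ketone cleanly, and this entry places the vinyl group unambiguously, which an aminomethylation of 3-methylbutan-2-one does not guarantee.

Step 2
Reactants: 2 4-methylpent-1-en-3-one
Product: 3 4-methyl-3-(triisopropylsilyloxy)penta-1,3-diene
Conditions: TIPSOTf (1.1 equiv), Et3N (1.5 equiv), CH2Cl2, 0 °C → rt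
Reagents that add atoms: triisopropylsilyl trifluoromethanesulfonate, CC(C)[Si](OS(=O)(=O)C(F)(F)F)(C(C)C)C(C)C
Why: Soft enolisation with O-silylation (silyl triflate and tertiary amine) can only use the isopropyl C–H, and the two methyl groups on the new alkene are identical, so a single 2-silyloxydiene without an E/Z question should result.

Step 3
Reactants: 3 4-methyl-3-(triisopropylsilyloxy)penta-1,3-diene (1.5 equiv); 4 2,6-dimethyl-1,4-benzoquinone
Product: 5 cis-fused enedione silyl enol ether, (4aS,8aR)-2,5,5,8a-tetramethyl-6-(triisopropylsilyloxy)-4a,5,8,8a-tetrahydronaphthalene-1,4-dione (drimane 5S,10R; H5 and the C10 methyl on the same face)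
Conditions: (S)-3,3-diphenyl-1-(o-tolyl)tetrahydro-1H,3H-pyrrolo[1,2-c][1,3,2]oxazaborole (20 mol %), Tf2NH (18 mol %), CH2Cl2, −78 → −40 °C; Et3N quench
Reagents that add atoms: none
Why: The N-protonated oxazaborolidine binds the more basic and sterically open C6 oxygen of 4 at the lone pair beside C5–H, lowers the quinone LUMO and triggers a concerted, asynchronous [4+2] cycloaddition; the reaction type is the oxazaborolidinium-catalysed enantioselective Diels–Alder reaction of methylated benzoquinones with 2-silyloxydienes. Ring A closes as a six-membered carbocycle by intermolecular [4+2] annulation, suprafacial on both partners, forming C1–C10 and C4–C5. C10 is set by the catalyst, whose C-phenyl group covers one face of the bound C5=C10 bond so that the diene enters from the other, and C5 follows from suprafacial addition, which places H5 cis to the C10 methyl. Site selectivity is not an issue because the twofold axis of 4 makes its two C(CH3)=CH bonds equivalent. Orientation is the selectivity that must be won: joining CMe2 to C10 would create two adjacent quaternary carbons, so the unsubstituted terminus C1 should take the methyl-bearing C10, the carbon made most electrophilic by the bound C6 carbonyl, while the dimethylated terminus, which carries the developing charge as a tertiary allylic centre, closes on the CH carbon C5. The bulky TIPS group favours the s-cis rotamer against the inward methyl group, resists protodesilylation by the acidic catalyst and marks C3 for the later carbinol.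

Step 4
Reactants: 5 cis-fused enedione silyl enol ether
Product: 6 trans-fused enedione silyl enol ether, (4aR,8aR)-2,5,5,8a-tetramethyl-6-(triisopropylsilyloxy)-4a,5,8,8a-tetrahydronaphthalene-1,4-dione (drimane 5R,10R; H5 opposite the C10 methyl)
Conditions: DBU (0.2 equiv), CH2Cl2, rt, argon
Reagents that add atoms: none
Why: Base-catalysed keto–enol epimerisation through the C5=C6 enolate under thermodynamic control should turn the cis- into the trans-fused enedione (C4 and C1 both equatorial on ring B), and it is placed here because C10 blocks aromatisation, the masked C3 ketone cannot start a retro-Michael opening that would aromatise ring B, and neither a C9 stereocentre nor a leaving group at C11 exists yet.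

Step 5
Reactants: 6 trans-fused enedione silyl enol ether
Product: 7 (5R,6S,10R)-6-hydroxy-3-(triisopropylsilyloxy)-11-nordrima-2,7-dien-9-one (C6 hydroxyl axial, on the face of the C10 methyl)
Conditions: NaBH4 (1.0 equiv), CeCl3·7H2O (1.1 equiv), MeOH–CH2Cl2, −78 °C
Reagents that add atoms: none
Why: In this Luche 1,2-reduction the C6 carbonyl, more basic through the vinylogous C8 methyl and open beside C7–H, should be activated and reduced in preference to the C9 carbonyl wedged between quaternary C10 and methyl-bearing C8, and hydride enters opposite the axial methyls on C4 and C10 to give the axial (6S) carbinol, a centre that is erased in step 12.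

Step 6
Reactants: 7 (5R,6S,10R)-6-hydroxy-3-(triisopropylsilyloxy)-11-nordrima-2,7-dien-9-one
Product: 8 (5S,6S,10R)-3-(triisopropylsilyloxy)drima-2,7,9(11)-trien-6-ol
Conditions: Cp2TiMe2 (3 equiv), toluene, 70 °C, dark
Reagents that add atoms: dimethyltitanocene, C[Ti](C)(C1C=CC=C1)C1C=CC=C1
Why: In the Petasis methylenation thermally formed Cp2Ti=CH2 adds to the hindered, non-enolisable C9 ketone through an oxatitanacyclobutane under non-basic conditions, so the γ-hydroxy enone is not isomerised to a 1,4-diketone, the free hydroxyl only consumes an extra equivalent, and the silyl enol ether is inert.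

Step 7
Reactants: 8 (5S,6S,10R)-3-(triisopropylsilyloxy)drima-2,7,9(11)-trien-6-ol
Product: 10 (5S,6S,9R,10S)-3-(triisopropylsilyloxy)drima-2,7-diene-6,11-diol, via bis-9-BBN adduct 9 (not isolated)
Conditions: 9-BBN (3 equiv), THF, 0 → 45 °C; then 3 M NaOH, 30% H2O2, 0 °C
Reagents that add atoms: 9-borabicyclo[3.3.1]nonane (boron and its carbon frame, in 9 only), [H]B1C2CCCC1CCC2; hydrogen peroxide (the C11 oxygen), OO
Why: In this hydroboration–oxidation 9-BBN places boron on the terminal C11 of the 1,1-disubstituted alkene (the trisubstituted C7=C8 and the hindered enol ether react far more slowly) and delivers hydrogen to C9 from the face opposite the axial C10 methyl, which sets (9R) with C11 equatorial and cis to that methyl.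

Step 8
Reactants: 10 (5S,6S,9R,10S)-3-(triisopropylsilyloxy)drima-2,7-diene-6,11-diol; 11 umbelliferone (7-hydroxycoumarin)
Product: 12 7-{[(5S,6S,9R,10S)-6-hydroxy-3-(triisopropylsilyloxy)drima-2,7-dien-11-yl]oxy}coumarin
Conditions: PPh3 (1.5 equiv), DIAD (1.5 equiv), THF (0.5 M), 0 °C → rt
Reagents that add atoms: none
Why: In the Mitsunobu etherification the acidic phenol displaces the oxyphosphonium of the primary C11 alcohol by SN2 without touching a stereocentre, while the axial C6 hydroxyl, flanked by two syn-axial methyl groups, is too hindered to be activated.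

Step 9
Reactants: 12 7-{[(5S,6S,9R,10S)-6-hydroxy-3-(triisopropylsilyloxy)drima-2,7-dien-11-yl]oxy}coumarin
Product: 13 7-{[(5S,6S,9R,10S)-6-hydroxy-3-oxodrim-7-en-11-yl]oxy}coumarin
Conditions: TBAF (1.2 equiv), AcOH (1.2 equiv), THF, 0 °C
Reagents that add atoms: none
Why: Fluoride-induced cleavage of the silyl enol ether with buffered TBAF and protonation at C2 releases the C3 ketone, safely at this point because C9 is no longer a carbonyl (no 1,5-diketone) and C6 is still a carbinol (no base-labile vinylogous β-aryloxy ketone).

Step 10
Reactants: 13 7-{[(5S,6S,9R,10S)-6-hydroxy-3-oxodrim-7-en-11-yl]oxy}coumarin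
Product: 14 7-{[(3R,5S,6S,9R,10S)-3,6-dihydroxydrim-7-en-11-yl]oxy}coumarin
Conditions: NaBH4 (1.5 equiv), MeOH–THF, 0 °C
Reagents that add atoms: none
Why: Borohydride reduction of a 4,4-dimethyl-3-ketone in a trans-decalin proceeds by axial hydride delivery from the face opposite the axial C4 and C10 methyls and should give the equatorial (3R) alcohol, while the coumarin lactone and the isolated alkene do not react at this temperature.

Step 11
Reactants: 14 7-{[(3R,5S,6S,9R,10S)-3,6-dihydroxydrim-7-en-11-yl]oxy}coumarin
Product: 15 7-{[(3R,5S,6S,9R,10S)-3-acetoxy-6-hydroxydrim-7-en-11-yl]oxy}coumarin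
Conditions: Ac2O (1.5 equiv), pyridine, rt (no DMAP)
Reagents that add atoms: acetic anhydride, CC(=O)OC(C)=O
Why: Site-selective acetylation should esterify the equatorial C3 hydroxyl while the axial C6 hydroxyl, 1,3-diaxial to two methyl groups, stays free.

Step 12
Reactants: 15 7-{[(3R,5S,6S,9R,10S)-3-acetoxy-6-hydroxydrim-7-en-11-yl]oxy}coumarin
Product: 16 target, 7-{[(3R,5S,9R,10S)-3-acetoxy-6-oxodrim-7-en-11-yl]oxy}coumarin
Conditions: Dess–Martin periodinane (1.3 equiv), NaHCO3, CH2Cl2, 0 °C → rt
Reagents that add atoms: none
Why: Dess–Martin oxidation of the remaining allylic alcohol under buffered, near-neutral conditions gives the C6 enone, helped by relief of 1,3-diaxial strain, and forming the enone last keeps C5, C9 and the C11 aryl ether away from any base (no epimerisation, no vinylogous E1cB loss of umbelliferone).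

Compound list
1 | 4-methylpent-1-en-3-ol (racemic) | C=CC(O)C(C)C | starting material
2 | 4-methylpent-1-en-3-one | C=CC(=O)C(C)C | intermediate
3 | 4-methyl-3-(triisopropylsilyloxy)penta-1,3-diene | C=CC(O[Si](C(C)C)(C(C)C)C(C)C)=C(C)C | intermediate
4 | 2,6-dimethyl-1,4-benzoquinone | CC1=CC(=O)C=C(C)C1=O | starting material
5 | cis-fused enedione silyl enol ether (5S,10R) | CC(C)[Si](C(C)C)(C(C)C)OC1=CC[C@@]2(C)C(=O)C(C)=CC(=O)[C@H]2C1(C)C | intermediate
6 | trans-fused enedione silyl enol ether (5R,10R) | CC(C)[Si](C(C)C)(C(C)C)OC1=CC[C@@]2(C)C(=O)C(C)=CC(=O)[C@@H]2C1(C)C | intermediate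
7 | (5R,6S,10R)-6-hydroxy-3-(triisopropylsilyloxy)-11-nordrima-2,7-dien-9-one | CC(C)[Si](C(C)C)(C(C)C)OC1=CC[C@@]2(C)C(=O)C(C)=C[C@H](O)[C@@H]2C1(C)C | intermediate
8 | (5S,6S,10R)-3-(triisopropylsilyloxy)drima-2,7,9(11)-trien-6-ol | CC(C)[Si](C(C)C)(C(C)C)OC1=CC[C@@]2(C)C(=C)C(C)=C[C@H](O)[C@@H]2C1(C)C | intermediate
9 | bis-9-BBN adduct (C11 borane, C6 borinate), not isolated | CC(C)[Si](C(C)C)(C(C)C)OC1=CC[C@@]2(C)[C@H](CB3C4CCCC3CCC4)C(C)=C[C@H](OB3C4CCCC3CCC4)[C@@H]2C1(C)C | intermediate
10 | (5S,6S,9R,10S)-3-(triisopropylsilyloxy)drima-2,7-diene-6,11-diol | CC(C)[Si](C(C)C)(C(C)C)OC1=CC[C@@]2(C)[C@H](CO)C(C)=C[C@H](O)[C@@H]2C1(C)C | intermediate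
11 | umbelliferone | O=c1ccc2ccc(O)cc2o1 | starting material
12 | C11 umbelliferyl ether, 6-hydroxy, 3-OTIPS enol ether | CC(C)[Si](C(C)C)(C(C)C)OC1=CC[C@@]2(C)[C@H](COc3ccc4ccc(=O)oc4c3)C(C)=C[C@H](O)[C@@H]2C1(C)C | intermediate
13 | C11 umbelliferyl ether, 6-hydroxy-3-ketone | O=C1CC[C@@]2(C)[C@H](COc3ccc4ccc(=O)oc4c3)C(C)=C[C@H](O)[C@@H]2C1(C)C | intermediate
14 | C11 umbelliferyl ether, (3R,6S)-diol | O[C@@H]1CC[C@@]2(C)[C@H](COc3ccc4ccc(=O)oc4c3)C(C)=C[C@H](O)[C@@H]2C1(C)C | intermediate
15 | C11 umbelliferyl ether, 3-acetate, 6-hydroxy | CC(=O)O[C@@H]1CC[C@@]2(C)[C@H](COc3ccc4ccc(=O)oc4c3)C(C)=C[C@H](O)[C@@H]2C1(C)C | intermediate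
16 | CNP0363962.1 | CC(=O)O[C@@H]1CC[C@@]2(C)[C@H](COc3ccc4ccc(=O)oc4c3)C(C)=CC(=O)[C@@H]2C1(C)C | target

Total step count: 12. Longest linear sequence: 12 steps (1 → 16); 4 and 11 are bought.

Steps most likely to fail

Step 3. Four things may go wrong.
- Orientational control may be lost, because the silyloxy group makes the hindered CMe2 terminus the electronically preferred partner of C10.
- A stepwise Mukaiyama–Michael addition may end in aromatisation of ring B instead of ring closure.
- The diene may react slowly, because its s-cis form is strained.
- Facial selectivity may be poor.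

The fallback gives up Lewis acid catalysis and absolute control in this step. Without a Lewis acid the C9 carbonyl, which is not weakened by vinylogous donation from the ring methyl groups, is the stronger acceptor, so electronic and steric preferences both send CMe2 to C5. Setting out from 3 and 4, heating in toluene (110 °C, sealed tube, BHT) should give 5 as a racemate, that is 5 together with the antipode of 5 F1. Preparative chromatography on a chiral stationary phase (amylose tris(3,5-dimethylphenylcarbamate), supercritical CO2/MeOH) separates the two, and the fallback comes back to the route at 5.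

Step 5. Site selectivity between the C6 and C9 carbonyls may be poor, since both are flanked by hindered carbons, or conjugate reduction of the enedione may compete. The fallback replaces selective reduction by exhaustive reduction and selective re-oxidation. Setting out from 6, DIBAL-H (2.5 equiv, CH2Cl2, −78 °C) reduces both carbonyls from the face opposite the C10 methyl to the 6,9-ene-diol F2. MnO2 (CH2Cl2, rt) should then oxidise only the equatorial C9 carbinol, whose axial C–H is aligned with the C7=C8 π system. The axial, doubly shielded C6 carbinol is left untouched, and the fallback comes back to the route at 7.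

Step 8. Substitution at the β-branched C11 may be slow, the allylic C6 hydroxyl may be activated in competition, or the homoallylic C7=C8 bond may participate in the displacement. The fallback forms the aryl–oxygen bond instead of the alkyl–oxygen bond, so no substitution at C11 is needed. Setting out from 10, cross-coupling of the primary alcohol with commercial 7-bromocoumarin gives the same ether. The conditions are [Pd(C3H5)Cl]2 (2 mol %), 2-(di-tert-butylphosphino)-3-methoxy-6-methyl-2',4',6'-triisopropylbiphenyl (6 mol %), Cs2CO3 and toluene at 90 °C, with the zerovalent palladium catalyst formed in situ. The hindered secondary C6 hydroxyl should couple far more slowly. The fallback comes back to the route at 12.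

Further compounds
F1 | step 3 | antipode of 5 (5R,10S, cis-fused) | CC(C)[Si](C(C)C)(C(C)C)OC1=CC[C@]2(C)C(=O)C(C)=CC(=O)[C@@H]2C1(C)C
F2 | step 5 | 6,9-ene-diol: 3-(triisopropylsilyloxy)-11-nordrima-2,7-diene-6,9-diol, trans-fused, both hydroxyls on the face of the C10 methyl | CC(C)[Si](C(C)C)(C(C)C)OC1=CC[C@@]2(C)[C@H](O)C(C)=C[C@H](O)[C@@H]2C1(C)C
F0 | step 8 | none | none
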